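**Plan**

1. Retrosynthesis (onocerane numbering: left bicycle C1–C10, bridge C11–C12, right bicycle C1′–C10′): cut C3–C4 of the left ring A (last ring), then C11–C12 between the halves, then C3′–C4′ of ring A′, then C9–C11 and C9′–C12, then the bonds from C10/C10′ to the arm and the methyl.
2. Forward: rings B and B′ are both (S)-carvone (1), and one carvone-derived ester feeds both halves. Ring A′ is closed in step 7, the halves are joined by mixed Kolbe electrolysis in step 11, and ring A is closed last in step 13.
3. Enabling feature: in each cis-fused ring A the gem-dimethyl carbon C4 hangs on the ring-fusion CH C5, and the carbinol C3 lies three carbons from quaternary C10. Carvone's isopropenyl group is therefore a latent tertiary C4 radical (an H atom to its CH2 makes the second methyl), and a 3-oxopropyl arm on C10 is its acceptor.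
4. Stereochemistry: C5/C5′ come from carvone; C10/C10′ from the alkylation order (methyl last, trans to isopropenyl, so the arm is cis and the ring fusion cis); C9/C9′ from epoxide → Wharton → Johnson–Claisen chirality transfer; C8′ from ester-directed hydrogenation; C3/C3′ from hydride addition to the convex face of the 3,3′-dione.

Key step: step 13

Remark: the target SMILES is read as having both bicycles cis-fused (H-5 and the C10 methyl on one face, likewise H-5′ and the C10′ methyl), the C9 and C9′ side chains cis to the angular methyls, both hydroxyls trans to them, and the C8′ methyl trans to the C9′ side chain; the route is planned for exactly this configuration.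

**Route**

Step 1
Reactants: 1 (S)-(+)-carvone; 2 2-(2-bromoethyl)-1,3-dioxolane
Product: 4 6-[2-(1,3-dioxolan-2-yl)ethyl]-2-methyl-5-(prop-1-en-2-yl)cyclohex-2-en-1-one (arm trans to isopropenyl; major epimer), via lithium dienolate 3 (not isolated)
Conditions: LiN(iPr)2, THF, −78 °C; then 2, DMPU, Bu4NI (cat.), −78 → 23 °C
Reagents that add atoms: none
Why: Ketone enolate alkylation: kinetic deprotonation at the α′-CH2 gives the cross-conjugated dienolate, which is C-alkylated by the primary halide; the new centre (mainly trans to isopropenyl) is erased again in step 2, so its ratio does not matter.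

Step 2
Reactants: 4 6-[2-(1,3-dioxolan-2-yl)ethyl]carvone
Product: 6 6-[2-(1,3-dioxolan-2-yl)ethyl]-2,6-dimethyl-5-(prop-1-en-2-yl)cyclohex-2-en-1-one (6-methyl trans and arm cis to isopropenyl), via lithium enolate 5 (not isolated)
Conditions: LiN(iPr)2, THF, −78 °C; then MeI, DMPU, −78 → 0 °C
Reagents that add atoms: iodomethane, CI
Why: Second enolate alkylation: the planar α′-enolate is methylated on the face away from the neighbouring isopropenyl group (held pseudo-axial by allylic strain), so the methyl ends trans and the acetal arm cis to isopropenyl, which sets quaternary C10 and, with it, the later cis ring fusion.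

Step 3
Reactants: 6 dialkylated carvone
Product: 7 2,3-epoxide of 6 (oxirane oxygen trans to isopropenyl; cis to the 6-methyl)
Conditions: H2O2 (30% aq), NaOH (cat.), MeOH, 0 °C
Reagents that add atoms: hydrogen peroxide, OO
Why: Weitz–Scheffer epoxidation: hydroperoxide adds only to the enone, axially at the β-carbon (C7) on the face opposite the isopropenyl-bearing C5 as in carvone itself, and the enolate closes the oxirane on that same face.

Step 4
Reactants: 7 epoxy ketone
Product: 10 4-[2-(1,3-dioxolan-2-yl)ethyl]-2,4-dimethyl-5-(prop-1-en-2-yl)cyclohex-2-en-1-ol (hydroxyl cis to the 4-methyl; trans to isopropenyl), via epoxy hydrazone 8 (not isolated), via alkenyl diazene 9 (not isolated)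
Conditions: N2H4·H2O, AcOH (cat.), MeOH, 0 → 23 °C
Reagents that add atoms: none
Why: Wharton transposition: the epoxy hydrazone opens to an alkenyl diazene that loses N2, which moves the double bond to C8=C9 and leaves the C7–O bond untouched, so the hydroxyl keeps the oxirane's face (cis to the C10 methyl).

Step 5
Reactants: 10 transposed allylic alcohol
Product: 12 ethyl 2-{6-[2-(1,3-dioxolan-2-yl)ethyl]-2,6-dimethyl-5-(prop-1-en-2-yl)cyclohex-2-en-1-yl}acetate (CH2CO2Et cis to the 6-methyl; trans to arm and isopropenyl), via mixed ketene acetal 11 (not isolated)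
Conditions: MeC(OEt)3, EtCO2H (cat.), 140 °C, EtOH distilled off
Reagents that add atoms: triethyl orthoacetate, CC(OCC)(OCC)OCC
Why: Johnson–Claisen rearrangement: the [3,3] shift is suprafacial, so the CH2CO2Et group is delivered to C9 on the face that carried the C7 hydroxyl (cis to the C10 methyl; trans to the arm) while the double bond returns to C7=C8.

Step 6
Reactants: 12 acetal ester
Product: 13 ethyl 2-[2,6-dimethyl-6-(3-oxopropyl)-5-(prop-1-en-2-yl)cyclohex-2-en-1-yl]acetate
Conditions: 1 M aq HCl, THF, 23 °C
Reagents that add atoms: water, O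
Why: Acid-catalysed acetal hydrolysis frees the aldehyde under conditions that leave the ester and both alkenes alone; no stereocentre is involved.

Step 7
Reactants: 13 aldehyde ester
Product: 14 ethyl 2-(6-hydroxy-2,5,5,8a-tetramethyl-1,4,4a,5,6,7,8,8a-octahydronaphthalen-1-yl)acetate (ring A′ closed; cis-fused; hydroxyl expected cis to the angular methyl)
Conditions: Fe(acac)3 (30 mol %), PhSiH3, EtOH, 60 °C, argon
Reagents that add atoms: none
Why: Iron-hydride HAT-initiated reductive radical cyclisation of an alkene-tethered aldehyde (the reaction type of the key step, here on the simpler ester): H-atom transfer to the isopropenyl CH2 gives the tertiary C4′ radical, which closes ring A′ 6-exo onto the formyl carbon; the cis fusion follows from the configurations of C5′ (from carvone) and C10′ (set in step 2), which hold the radical carbon and the arm on one face of ring B′, and the carbinol centre, expected with oxygen pseudo-equatorial (cis to the C10′ methyl), is re-set in steps 14 and 15.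

Step 8
Reactants: 14 bicyclic hydroxy ester
Product: 15 ethyl 2-(6-hydroxy-2,5,5,8a-tetramethyldecahydronaphthalen-1-yl)acetate (2-methyl trans to the side chain)
Conditions: [Ir(cod)(PCy3)(py)]PF6 (10 mol %), H2 (1 atm), CH2Cl2, 23 °C
Reagents that add atoms: none
Why: Directed homogeneous hydrogenation: the ester carbonyl of the C9′ side chain binds the cationic iridium centre and both hydrogens enter the C7′=C8′ bond from the side-chain face, which sets H-8′ cis and the C8′ methyl trans to the side chain.

Step 9
Reactants: 15 saturated hydroxy ester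
Product: 16 2-(6-hydroxy-2,5,5,8a-tetramethyldecahydronaphthalen-1-yl)acetic acid
Conditions: LiOH·H2O, THF/MeOH/H2O, 50 °C; then 1 M HCl
Reagents that add atoms: lithium hydroxide, [Li+].[OH-]
Why: Ester saponification; no stereocentre is α to the carbonyl, so none is touched.

Step 10
Reactants: 12 acetal ester
Product: 17 2-{6-[2-(1,3-dioxolan-2-yl)ethyl]-2,6-dimethyl-5-(prop-1-en-2-yl)cyclohex-2-en-1-yl}acetic acid
Conditions: LiOH·H2O, THF/MeOH/H2O, 40 °C; then 1 M HCl to pH 4, 0 °C
Reagents that add atoms: lithium hydroxide, [Li+].[OH-]
Why: Ester saponification; the dioxolane survives the basic medium and the brief cold acidification.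

Step 11
Reactants: 16 right-half hydroxy acid; 17 left-half acid
Product: 18 1-(left monocycle)-2-(right bicycle)ethane: cross-coupled acetal alcohol
Conditions: 16 (1 equiv), 17 (4 equiv), KOH (10 mol %), MeOH, Pt anode and cathode, undivided cell, constant current, 20 °C
Reagents that add atoms: none
Why: Mixed Kolbe electrolysis: anodic decarboxylation of the two β-branched acetic acids gives the primary C12 and C11 radicals, whose combination forms the C11–C12 bond without touching a stereocentre; the earlier acid 17 is used in excess so that 16 is channelled into the cross product, and the hydroxyl-free dimer of 17 should separate easily.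

Step 12
Reactants: 18 cross-coupled acetal
Product: 19 cross-coupled aldehyde (3-oxopropyl arm on C10)
Conditions: 1 M aq HCl, THF, 23 °C
Reagents that add atoms: water, O
Why: Acid-catalysed acetal hydrolysis; the secondary alcohol, the isopropenyl group and the ring alkene are inert under these conditions.

Step 13
Reactants: 19 cross-coupled aldehyde
Product: 20 3,3′-bis-epimer of the target (all four rings closed; both hydroxyls expected cis to the angular methyls)
Conditions: Fe(acac)3 (30 mol %), PhSiH3 (2.5 equiv), EtOH/THF, 60 °C, argon, 0.01 M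
Reagents that add atoms: none
Why: Fe(acac)3 and PhSiH3 form an iron hydride that transfers a hydrogen atom to the CH2 terminus of the isopropenyl group (this makes the second methyl of C4), the tertiary C4 radical adds to the formyl carbon C3 of the cis-disposed 3-oxopropyl arm, and the resulting alkoxy radical is reduced by divalent iron and protonated by ethanol. The closest known reaction type is the iron-hydride HAT-initiated reductive radical cyclisation of alkene-tethered carbonyl compounds (ketones intramolecularly, aldehydes also intermolecularly). Ring A closes in the 6-exo-trig mode onto the C=O bond through a chair-like transition state. The ring fusion is not at issue, because C5 and C10 already carry the radical carbon and the arm on the same face of ring B; the only new stereocentre is C3, where the oxygen is expected pseudo-equatorial in the chair that keeps C4 equatorial on ring B, which puts the hydroxyl cis to the C10 methyl, and this centre is deliberately re-set in steps 14 and 15. The step needs HAT to the isopropenyl group in preference to the trisubstituted C7=C8 alkene, which the unhindered 1,1-disubstituted terminus secures, and ring closure faster than reduction of the radical, which the fast 6-exo addition to an aldehyde and the dilution secure.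

Step 14
Reactants: 20 bis-epimeric diol
Product: 21 3,3′-dione
Conditions: DMP (1,1,1-triacetoxy-1,1-dihydro-1,2-benziodoxol-3(1H)-one, 3 equiv), CH2Cl2, 23 °C
Reagents that add atoms: none
Why: Hypervalent-iodine oxidation of both secondary carbinols gives the dione and so erases the two carbinol centres formed without reliable control in steps 7 and 13; C4 and C4′ are quaternary, so no other centre can epimerise.

Step 15
Reactants: 21 3,3′-dione
Product: 22 target diol
Conditions: NaBH4, MeOH/THF, −20 → 0 °C
Reagents that add atoms: none
Why: Borohydride reduction of both ketones: in each cis-fused bicycle hydride should add to the convex face of ring A (the face of the angular methyl and H-5; axial attack in the chair that has the angular methyl equatorial on ring A), which places both hydroxyls trans to the angular methyls as in the target, and the trisubstituted alkene is inert.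

**Compound list**

1 | (S)-(+)-carvone, (5S)-2-methyl-5-(prop-1-en-2-yl)cyclohex-2-en-1-one | CC1=CC[C@@H](CC1=O)C(C)=C | starting material
2 | 2-(2-bromoethyl)-1,3-dioxolane | BrCCC1OCCO1 | starting material
3 | cross-conjugated lithium dienolate of 1 (not isolated) | [Li]OC1=C[C@@H](C(C)=C)CC=C1C | intermediate
4 | 6-[2-(1,3-dioxolan-2-yl)ethyl]-2-methyl-5-(prop-1-en-2-yl)cyclohex-2-en-1-one, arm trans to isopropenyl (major epimer) | CC1=CC[C@H](C(C)=C)[C@@H](CCC2OCCO2)C1=O | intermediate
5 | lithium enolate of 4 (not isolated) | [Li]OC1=C(CCC2OCCO2)[C@@H](C(C)=C)CC=C1C | intermediate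
6 | 6-[2-(1,3-dioxolan-2-yl)ethyl]-2,6-dimethyl-5-(prop-1-en-2-yl)cyclohex-2-en-1-one, 6-methyl trans and arm cis to isopropenyl | CC1=CC[C@H](C(C)=C)[C@](C)(CCC2OCCO2)C1=O | intermediate
7 | 2,3-epoxide of 6, oxirane oxygen trans to isopropenyl and cis to the 6-methyl | C[C@]12O[C@H]1C[C@H](C(C)=C)[C@](C)(CCC3OCCO3)C2=O | intermediate
8 | hydrazone of 7 (not isolated) | C[C@]12O[C@H]1C[C@H](C(C)=C)[C@](C)(CCC3OCCO3)C2=NN | intermediate
9 | 3-diazenyl-4-[2-(1,3-dioxolan-2-yl)ethyl]-2,4-dimethyl-5-(prop-1-en-2-yl)cyclohex-2-en-1-ol (not isolated) | CC1=C(N=N)[C@@](C)(CCC2OCCO2)[C@@H](C(C)=C)C[C@@H]1O | intermediate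
10 | 4-[2-(1,3-dioxolan-2-yl)ethyl]-2,4-dimethyl-5-(prop-1-en-2-yl)cyclohex-2-en-1-ol, hydroxyl cis to the 4-methyl and trans to isopropenyl | CC1=C[C@@](C)(CCC2OCCO2)[C@@H](C(C)=C)C[C@@H]1O | intermediate
11 | 1-ethoxyvinyl ether (mixed ketene acetal) of 10 (not isolated) | CC1=C[C@@](C)(CCC2OCCO2)[C@@H](C(C)=C)C[C@@H]1OC(=C)OCC | intermediate
12 | ethyl 2-{6-[2-(1,3-dioxolan-2-yl)ethyl]-2,6-dimethyl-5-(prop-1-en-2-yl)cyclohex-2-en-1-yl}acetate, CH2CO2Et cis to the 6-methyl, trans to arm and isopropenyl | CCOC(=O)C[C@H]1C(C)=CC[C@H](C(C)=C)[C@]1(C)CCC2OCCO2 | intermediate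
13 | ethyl 2-[2,6-dimethyl-6-(3-oxopropyl)-5-(prop-1-en-2-yl)cyclohex-2-en-1-yl]acetate, configuration as 12 | CCOC(=O)C[C@H]1C(C)=CC[C@H](C(C)=C)[C@]1(C)CCC=O | intermediate
14 | ethyl 2-(6-hydroxy-2,5,5,8a-tetramethyl-1,4,4a,5,6,7,8,8a-octahydronaphthalen-1-yl)acetate, cis-fused, side chain and hydroxyl both cis to the 8a-methyl | CCOC(=O)C[C@H]1C(C)=CC[C@@H]2C(C)(C)[C@@H](O)CC[C@]12C | intermediate
15 | ethyl 2-(6-hydroxy-2,5,5,8a-tetramethyldecahydronaphthalen-1-yl)acetate, as 14 with the 2-methyl trans to the side chain | CCOC(=O)C[C@H]1[C@H](C)CC[C@@H]2C(C)(C)[C@@H](O)CC[C@]12C | intermediate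
16 | 2-(6-hydroxy-2,5,5,8a-tetramethyldecahydronaphthalen-1-yl)acetic acid, configuration as 15 | OC(=O)C[C@H]1[C@H](C)CC[C@@H]2C(C)(C)[C@@H](O)CC[C@]12C | intermediate
17 | 2-{6-[2-(1,3-dioxolan-2-yl)ethyl]-2,6-dimethyl-5-(prop-1-en-2-yl)cyclohex-2-en-1-yl}acetic acid, configuration as 12 | OC(=O)C[C@H]1C(C)=CC[C@H](C(C)=C)[C@]1(C)CCC2OCCO2 | intermediate
18 | cross-coupled acetal alcohol: the monocycle of 17 and the bicycle of 16 joined by CH2–CH2 (C11–C12) | CC1=CC[C@H](C(C)=C)[C@](C)(CCC2OCCO2)[C@H]1CC[C@H]1[C@H](C)CC[C@@H]2C(C)(C)[C@@H](O)CC[C@]12C | intermediate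
19 | cross-coupled aldehyde: as 18 with a 3-oxopropyl arm on C10 | CC1=CC[C@H](C(C)=C)[C@](C)(CCC=O)[C@H]1CC[C@H]1[C@H](C)CC[C@@H]2C(C)(C)[C@@H](O)CC[C@]12C | intermediate
20 | 3,3′-bis-epimer of the target, both hydroxyls cis to the angular methyls | CC1=CC[C@@H]2C(C)(C)[C@@H](O)CC[C@]2(C)[C@H]1CC[C@H]1[C@H](C)CC[C@@H]2C(C)(C)[C@@H](O)CC[C@@]21C | intermediate
21 | 3,3′-dione of the target skeleton | CC1=CC[C@@H]2C(C)(C)C(=O)CC[C@]2(C)[C@H]1CC[C@H]1[C@H](C)CC[C@@H]2C(C)(C)C(=O)CC[C@@]21C | intermediate
22 | target diol (CNP0194061.2) | CC1=CC[C@@H]2C(C)(C)[C@H](O)CC[C@]2(C)[C@H]1CC[C@H]1[C@H](C)CC[C@@H]2C(C)(C)[C@H](O)CC[C@@]21C | target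

**Step count and risks**

Total steps: 15. Longest linear sequence: 14 (steps 1–9 and 11–15).

Step 11 is the most exposed. Radical pairing is statistical, and the anode may over-oxidise the two alkenes of the left-hand acid, so material may be lost to symmetrical dimers and methoxylated by-products. The fallback sets out from acids 16 and 17. Each is esterified with N-hydroxyphthalimide and N,N′-diisopropylcarbodiimide to its redox-active ester: the N-acyloxyphthalimide of the right-hand acid F1 and the N-acyloxyphthalimide of the left-hand acid F2 (used in excess). The two esters are then joined by nickel-electrocatalytic doubly decarboxylative cross-coupling at the cathode (NiCl2·6H2O, bipyridine-type ligand, AgNO3, Mg anode, DMF), where no oxidising potential reaches the alkenes. This returns to the route at 18.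

Step 4 may stall because hydrazone formation at a carbonyl flanked by a quaternary carbon and the oxirane carbon is slow; hydrazine may then open the oxirane instead.

Step 13 may give simple reduction of the isopropenyl group if addition of the tertiary radical to the formyl group is slow or reverses by fragmentation of the alkoxy radical; hydrogen-atom transfer to the ring alkene is a second drain. The fallback sets out from aldehyde 19. Hydroxylamine-O-sulfonic acid converts the aldehyde into the nitrile F3. The same iron-hydride conditions close ring A onto the nitrile, a known and practically irreversible acceptor, to give the ketimine F4, which is hydrolysed on acidic work-up to the 3-keto 3′-alcohol F5. DMP oxidation of the remaining carbinol returns to the route at 21.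

Further compounds
F1 | step 11 | N-acyloxyphthalimide of acid 16 | O=C(C[C@H]1[C@H](C)CC[C@@H]2C(C)(C)[C@@H](O)CC[C@]12C)ON1C(=O)c2ccccc2C1=O
F2 | step 11 | N-acyloxyphthalimide of acid 17 | O=C(C[C@H]1C(C)=CC[C@H](C(C)=C)[C@]1(C)CCC1OCCO1)ON1C(=O)c2ccccc2C1=O
F3 | step 13 | nitrile corresponding to aldehyde 19 (2-cyanoethyl arm on C10) | CC1=CC[C@H](C(C)=C)[C@](C)(CCC#N)[C@H]1CC[C@H]1[C@H](C)CC[C@@H]2C(C)(C)[C@@H](O)CC[C@]12C
F4 | step 13 | tetracyclic 3-ketimine with the 3′-hydroxyl | CC1=CC[C@@H]2C(C)(C)C(=N)CC[C@]2(C)[C@H]1CC[C@H]1[C@H](C)CC[C@@H]2C(C)(C)[C@@H](O)CC[C@@]21C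
F5 | step 13 | tetracyclic 3-ketone with the 3′-hydroxyl | CC1=CC[C@@H]2C(C)(C)C(=O)CC[C@]2(C)[C@H]1CC[C@H]1[C@H](C)CC[C@@H]2C(C)(C)[C@@H](O)CC[C@@]21C
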